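**Strategy.** Both pyran rings are cut across C3–C4 and O1–C2, each into an ortho-quinone methide and an arylacetaldehyde. The key step closes the 4-unsubstituted chroman (chroman 2) last: a chiral enamine of the complete 4-arylisoflavan acetaldehyde attacks, through the future C3, the methylene C4 of a sulfone-masked quinone methide, whose phenoxide O1 then closes onto C2, fixing C3 under catalyst control. It exploits that O1 and C4 of chroman 2 sit ortho on its resorcinol ring, with the 7-oxygen para to C4a, while C3 is benzylic to the central ring and α to a latent C2 carbonyl. The aldehyde precursor arises by the same annulation on a brominated central ring.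

Key step: step 8

Locants: chroman 1 is the 3,4-diaryl chroman, chroman 2 the 4-unsubstituted chroman, and the central ring is the benzene that joins C4 of chroman 1 to C3 of chroman 2.

Assumption: lactols 11 and 19 are carried as mixtures of C2 anomers and quinone methide 10 has no defined double-bond geometry; neither element survives into the target, so both are left undefined in the SMILES.

Step 1
Reactants: 1 3-bromo-5-methoxyphenol
Product: 2 (3-bromo-5-methoxyphenoxy)triisopropylsilane
Conditions: iPr3SiCl, imidazole, DMF, rt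
Reagents that add atoms: triisopropylsilyl chloride, CC(C)[Si](Cl)(C(C)C)C(C)C
Why: Silylation of the phenol (silyl ether formation) installs a bulky, non-coordinating group that shields both of its ortho C–H bonds in step 2 and is removed in step 10.

Step 2
Reactants: 2 (3-bromo-5-methoxyphenoxy)triisopropylsilane; 3 4-(benzyloxy)-2-hydroxybenzaldehyde
Product: 6 rac-[4-(benzyloxy)-2-hydroxyphenyl][2-bromo-6-methoxy-4-(triisopropylsilyloxy)phenyl]methanol, via aryllithium 4 (not isolated), via sodium phenolate 5 (not isolated)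
Conditions: 2, LiN(iPr)2, THF, −78 °C; then 5 (from 3, NaH, THF, 0 °C), −78 to −45 °C; aq. NH4Cl
Reagents that add atoms: none
Why: Deprotonative ortho-lithiation takes the most acidic C–H, the one flanked by Br and OMe (the C–H bonds next to the silyl ether are shielded, and the lithiated carbon is para to silicon, so no silyl migration can follow), and 1,2-addition of the aryllithium to the phenolate-masked aldehyde gives the ortho-hydroxybenzhydrol, whose racemic carbinol centre is erased in step 4.

Step 3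
Reactants: 7 2-(benzyloxy)-4,5-dimethoxybenzaldehyde
Product: 9 2-[2-(benzyloxy)-4,5-dimethoxyphenyl]acetaldehyde, via enol ether 8 (not isolated)
Conditions: Ph3P(CH2OMe)Cl, KOtBu, THF, 0 °C to rt; then 2 M HCl, THF, 45 °C
Reagents that add atoms: (methoxymethyl)triphenylphosphonium chloride, COC[P+](c1ccccc1)(c1ccccc1)c1ccccc1.[Cl-]; water, O
Why: Wittig methoxymethylenation followed by acid hydrolysis of the enol ether is the standard one-carbon homologation of an aryl aldehyde to an arylacetaldehyde; no stereocentre is formed.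

Step 4
Reactants: 6 rac-[4-(benzyloxy)-2-hydroxyphenyl][2-bromo-6-methoxy-4-(triisopropylsilyloxy)phenyl]methanol; 9 2-[2-(benzyloxy)-4,5-dimethoxyphenyl]acetaldehyde
Product: 11 (3R,4S)-7-(benzyloxy)-3-[2-(benzyloxy)-4,5-dimethoxyphenyl]-4-[2-bromo-6-methoxy-4-(triisopropylsilyloxy)phenyl]chroman-2-ol (C2 anomers), via quinone methide 10 (not isolated)
Conditions: (R)-α,α-diphenylprolinol trimethylsilyl ether (20 mol%), PhCO2H (20 mol%), CH2Cl2, 0 °C to rt
Reagents that add atoms: none
Why: Amine/acid-promoted dehydration of the donor-stabilised ortho-hydroxybenzhydrol gives quinone methide 10, to which the E-enamine of 9 adds (Michael addition, then 6-exo-trig hemiacetalisation; amine-catalysed formal [4+2] annulation of aldehydes with ortho-quinone methides): C3 is set by the (R)-catalyst, which shields one enamine face, and C4 by the open synclinal transition state that places the two aryl groups trans, while bromine, the smallest workable ortho group on the central ring, keeps the hindered C4 accessible.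

Step 5
Reactants: 11 (3R,4S)-7-(benzyloxy)-3-[2-(benzyloxy)-4,5-dimethoxyphenyl]-4-[2-bromo-6-methoxy-4-(triisopropylsilyloxy)phenyl]chroman-2-ol
Product: 12 (3R,4S)-7-(benzyloxy)-3-[2-(benzyloxy)-4,5-dimethoxyphenyl]-4-[2-bromo-6-methoxy-4-(triisopropylsilyloxy)phenyl]chromane
Conditions: Et3SiH, BF3·OEt2, CH2Cl2, −78 to −20 °C
Reagents that add atoms: none
Why: Ionic hydrogenation of the lactol (Lewis acid ionisation to the cyclic oxocarbenium ion, hydride transfer from the silane) turns C2 into CH2 without touching C3 or C4; low temperature and excess silane should make hydride capture faster than loss of the C3 proton.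

Step 6
Reactants: 12 (3R,4S)-7-(benzyloxy)-3-[2-(benzyloxy)-4,5-dimethoxyphenyl]-4-[2-bromo-6-methoxy-4-(triisopropylsilyloxy)phenyl]chromane; 13 (E)-2-(2-ethoxyethenyl)-4,4,5,5-tetramethyl-1,3,2-dioxaborolane
Product: 15 2-{2-[(3R,4S)-7-(benzyloxy)-3-[2-(benzyloxy)-4,5-dimethoxyphenyl]chroman-4-yl]-3-methoxy-5-(triisopropylsilyloxy)phenyl}acetaldehyde, via enol ether 14 (not isolated)
Conditions: Pd(OAc)2 (5 mol%), 2-dicyclohexylphosphino-2′,6′-dimethoxybiphenyl (SPhos, 10 mol%), K3PO4, toluene/H2O, 80 °C; then 2 M HCl, THF, rt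
Reagents that add atoms: water, O
Why: Suzuki–Miyaura coupling of the ortho-hindered, electron-rich aryl bromide with the alkenylboronate is supported by the bulky biarylphosphine, and acid hydrolysis of the resulting enol ether unmasks the arylacetaldehyde; the stereocentres of chroman 1 are not involved.

Step 7
Reactants: 3 4-(benzyloxy)-2-hydroxybenzaldehyde
Product: 17 5-(benzyloxy)-2-{[(4-methylphenyl)sulfonyl]methyl}phenol, via benzyl alcohol 16 (not isolated)
Conditions: NaBH4, EtOH, 0 °C; then p-TolSO2Na, HCO2H, H2O, rt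
Reagents that add atoms: sodium p-toluenesulfinate, Cc1ccc(cc1)S(=O)[O-].[Na+]
Why: Hydride reduction of the aldehyde, then acid ionisation of the para-alkoxy ortho-hydroxybenzyl alcohol and S-alkylation of the sulfinate, gives the sulfone as a storable precursor of quinone methide 18; no stereocentre is formed.

Step 8
Reactants: 15 2-{2-[(3R,4S)-7-(benzyloxy)-3-[2-(benzyloxy)-4,5-dimethoxyphenyl]chroman-4-yl]-3-methoxy-5-(triisopropylsilyloxy)phenyl}acetaldehyde; 17 5-(benzyloxy)-2-{[(4-methylphenyl)sulfonyl]methyl}phenol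
Product: 19 (3R)-7-(benzyloxy)-3-{2-[(3R,4S)-7-(benzyloxy)-3-[2-(benzyloxy)-4,5-dimethoxyphenyl]chroman-4-yl]-3-methoxy-5-(triisopropylsilyloxy)phenyl}chroman-2-ol (C2 anomers), via quinone methide 18 (not isolated)
Conditions: (R)-α,α-diphenylprolinol trimethylsilyl ether (20 mol%), Na2CO3, CH2Cl2, 0 °C to rt, 17 added in portions
Reagents that add atoms: none
Why: The secondary amine condenses with aldehyde 15 to the E-enamine, Na2CO3 releases quinone methide 18 from sulfone 17 by 1,4-elimination of sulfinate, and the enamine carbon (future C3 of chroman 2) adds to the exocyclic methylene (C4) in a Michael addition that restores the aromatic ring as a phenoxide. The phenoxide oxygen (O1) then closes onto the iminium carbon (C2) in a 6-exo-trig closure and hydrolysis returns the catalyst and leaves lactol 19; the closest known reaction type is the amine-catalysed formal [4+2] annulation (Michael addition–hemiacetalisation) of aldehydes with ortho-quinone methides released from 2-(sulfonylmethyl)phenols. C3 of chroman 2 is set by the catalyst: its diphenyl(silyloxy)methyl group shields one face of the enamine, and by the model that holds for Michael additions of such enamines the (R)-catalyst should give 3R when the aryl group outranks the new CH2 group, while C2 forms as an anomeric mixture that step 9 erases. The step needs chemoselectivity for C-alkylation by the enamine over N-alkylation of the catalyst or self-condensation of 18, which the hindered nitrogen, the slow base-gated release of 18 and the tempering of C4 by the para benzyloxy group should secure. It also needs catalyst control to override the C3 and C4 centres of chroman 1, which sit on the far side of the central ring from the reacting carbon. No regiochemical issue arises, because only the methylene terminus of 18 is electrophilic and only the α-carbon of the enamine is nucleophilic.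

Step 9
Reactants: 19 (3R)-7-(benzyloxy)-3-{2-[(3R,4S)-7-(benzyloxy)-3-[2-(benzyloxy)-4,5-dimethoxyphenyl]chroman-4-yl]-3-methoxy-5-(triisopropylsilyloxy)phenyl}chroman-2-ol
Product: 20 (3R,4S)-7-(benzyloxy)-3-[2-(benzyloxy)-4,5-dimethoxyphenyl]-4-{2-[(3R)-7-(benzyloxy)chroman-3-yl]-6-methoxy-4-(triisopropylsilyloxy)phenyl}chromane
Conditions: Et3SiH, BF3·OEt2, CH2Cl2, −78 to −20 °C
Reagents that add atoms: none
Why: The same ionic hydrogenation as in step 5 reduces the lactol carbon C2 of chroman 2 to CH2 and so keeps the O1–C2 bond made in step 8; C3 of chroman 2 should be retained because hydride capture by the aryloxycarbenium ion at −78 °C is faster than loss of the benzylic C3 proton.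

Step 10
Reactants: 20 (3R,4S)-7-(benzyloxy)-3-[2-(benzyloxy)-4,5-dimethoxyphenyl]-4-{2-[(3R)-7-(benzyloxy)chroman-3-yl]-6-methoxy-4-(triisopropylsilyloxy)phenyl}chromane
Product: 22 (3R,4S)-3-(2-hydroxy-4,5-dimethoxyphenyl)-4-{4-hydroxy-2-[(3R)-7-hydroxychroman-3-yl]-6-methoxyphenyl}chroman-7-ol, via phenol 21 (not isolated)
Conditions: Bu4NF, THF, 0 °C; then AcOH, MeOH, Pd/C (10% Pd on carbon), H2 (1 atm), rt
Reagents that add atoms: none
Why: Fluoride cleaves the aryl silyl ether and hydrogenolysis then removes the three benzyl ethers in the same flask, leaving the methyl ethers, the chroman C–O bonds and all three stereocentres untouched.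

**Compound list**

1 | 3-bromo-5-methoxyphenol | COc1cc(O)cc(Br)c1 | starting material
2 | (3-bromo-5-methoxyphenoxy)triisopropylsilane | COc1cc(O[Si](C(C)C)(C(C)C)C(C)C)cc(Br)c1 | intermediate
3 | 4-(benzyloxy)-2-hydroxybenzaldehyde | O=Cc1ccc(OCc2ccccc2)cc1O | starting material
4 | [2-bromo-6-methoxy-4-(triisopropylsilyloxy)phenyl]lithium (not isolated) | [Li]c1c(OC)cc(O[Si](C(C)C)(C(C)C)C(C)C)cc1Br | intermediate
5 | sodium 5-(benzyloxy)-2-formylphenolate (not isolated) | O=Cc1ccc(OCc2ccccc2)cc1[O-].[Na+] | intermediate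
6 | rac-[4-(benzyloxy)-2-hydroxyphenyl][2-bromo-6-methoxy-4-(triisopropylsilyloxy)phenyl]methanol | OC(c1ccc(OCc2ccccc2)cc1O)c1c(OC)cc(O[Si](C(C)C)(C(C)C)C(C)C)cc1Br | intermediate
7 | 2-(benzyloxy)-4,5-dimethoxybenzaldehyde | COc1cc(C=O)c(OCc2ccccc2)cc1OC | starting material
8 | 1-(benzyloxy)-4,5-dimethoxy-2-(2-methoxyethenyl)benzene, E/Z mixture (not isolated) | COC=Cc1cc(OC)c(OC)cc1OCc1ccccc1 | intermediate
9 | 2-[2-(benzyloxy)-4,5-dimethoxyphenyl]acetaldehyde | O=CCc1cc(OC)c(OC)cc1OCc1ccccc1 | intermediate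
10 | 3-(benzyloxy)-6-{[2-bromo-6-methoxy-4-(triisopropylsilyloxy)phenyl]methylidene}cyclohexa-2,4-dien-1-one (not isolated) | O=C1C=C(OCc2ccccc2)C=CC1=Cc1c(OC)cc(O[Si](C(C)C)(C(C)C)C(C)C)cc1Br | intermediate
11 | (3R,4S)-7-(benzyloxy)-3-[2-(benzyloxy)-4,5-dimethoxyphenyl]-4-[2-bromo-6-methoxy-4-(triisopropylsilyloxy)phenyl]chroman-2-ol (C2 anomers) | COc1cc(OCc2ccccc2)c([C@@H]2C(O)Oc3cc(OCc4ccccc4)ccc3[C@H]2c2c(OC)cc(O[Si](C(C)C)(C(C)C)C(C)C)cc2Br)cc1OC | intermediate
12 | (3R,4S)-7-(benzyloxy)-3-[2-(benzyloxy)-4,5-dimethoxyphenyl]-4-[2-bromo-6-methoxy-4-(triisopropylsilyloxy)phenyl]chromane | COc1cc(OCc2ccccc2)c([C@@H]2COc3cc(OCc4ccccc4)ccc3[C@H]2c2c(OC)cc(O[Si](C(C)C)(C(C)C)C(C)C)cc2Br)cc1OC | intermediate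
13 | (E)-2-(2-ethoxyethenyl)-4,4,5,5-tetramethyl-1,3,2-dioxaborolane | CCO/C=C/B1OC(C)(C)C(C)(C)O1 | starting material
14 | (3R,4S)-7-(benzyloxy)-3-[2-(benzyloxy)-4,5-dimethoxyphenyl]-4-{2-[(E)-2-ethoxyethenyl]-6-methoxy-4-(triisopropylsilyloxy)phenyl}chromane (not isolated) | COc1cc(OCc2ccccc2)c([C@@H]2COc3cc(OCc4ccccc4)ccc3[C@H]2c2c(OC)cc(O[Si](C(C)C)(C(C)C)C(C)C)cc2/C=C/OCC)cc1OC | intermediate
15 | 2-{2-[(3R,4S)-7-(benzyloxy)-3-[2-(benzyloxy)-4,5-dimethoxyphenyl]chroman-4-yl]-3-methoxy-5-(triisopropylsilyloxy)phenyl}acetaldehyde | COc1cc(OCc2ccccc2)c([C@@H]2COc3cc(OCc4ccccc4)ccc3[C@H]2c2c(OC)cc(O[Si](C(C)C)(C(C)C)C(C)C)cc2CC=O)cc1OC | intermediate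
16 | 5-(benzyloxy)-2-(hydroxymethyl)phenol (not isolated) | OCc1ccc(OCc2ccccc2)cc1O | intermediate
17 | 5-(benzyloxy)-2-{[(4-methylphenyl)sulfonyl]methyl}phenol | Cc1ccc(cc1)S(=O)(=O)Cc1ccc(OCc2ccccc2)cc1O | intermediate
18 | 3-(benzyloxy)-6-methylidenecyclohexa-2,4-dien-1-one (not isolated) | C=C1C=CC(OCc2ccccc2)=CC1=O | intermediate
19 | (3R)-7-(benzyloxy)-3-{2-[(3R,4S)-7-(benzyloxy)-3-[2-(benzyloxy)-4,5-dimethoxyphenyl]chroman-4-yl]-3-methoxy-5-(triisopropylsilyloxy)phenyl}chroman-2-ol (C2 anomers) | COc1cc(OCc2ccccc2)c([C@@H]2COc3cc(OCc4ccccc4)ccc3[C@H]2c2c(OC)cc(O[Si](C(C)C)(C(C)C)C(C)C)cc2[C@@H]2C(O)Oc3cc(OCc4ccccc4)ccc3C2)cc1OC | intermediate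
20 | (3R,4S)-7-(benzyloxy)-3-[2-(benzyloxy)-4,5-dimethoxyphenyl]-4-{2-[(3R)-7-(benzyloxy)chroman-3-yl]-6-methoxy-4-(triisopropylsilyloxy)phenyl}chromane | COc1cc(OCc2ccccc2)c([C@@H]2COc3cc(OCc4ccccc4)ccc3[C@H]2c2c(OC)cc(O[Si](C(C)C)(C(C)C)C(C)C)cc2[C@@H]2COc3cc(OCc4ccccc4)ccc3C2)cc1OC | intermediate
21 | 4-[(3R,4S)-7-(benzyloxy)-3-[2-(benzyloxy)-4,5-dimethoxyphenyl]chroman-4-yl]-3-[(3R)-7-(benzyloxy)chroman-3-yl]-5-methoxyphenol (not isolated) | COc1cc(OCc2ccccc2)c([C@@H]2COc3cc(OCc4ccccc4)ccc3[C@H]2c2c(OC)cc(O)cc2[C@@H]2COc3cc(OCc4ccccc4)ccc3C2)cc1OC | intermediate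
22 | (3R,4S)-3-(2-hydroxy-4,5-dimethoxyphenyl)-4-{4-hydroxy-2-[(3R)-7-hydroxychroman-3-yl]-6-methoxyphenyl}chroman-7-ol | COc1cc(O)c([C@@H]2COc3cc(O)ccc3[C@H]2c2c(OC)cc(O)cc2[C@@H]2COc3cc(O)ccc3C2)cc1OC | target

**Step count.** Total: 10 steps. Longest linear sequence: 8 steps (1, 2, 4, 5, 6, 8, 9, 10).

**Steps most likely to fail**

Step 8. N-alkylation of the amine catalyst and oligomerisation of the unsubstituted quinone methide may outrun C–C bond formation, or the lactol may lose its C3 configuration by ring opening and renewed enamine formation. The fallback sets out from 15. Pinnick oxidation (NaClO2, NaH2PO4, 2-methyl-2-butene, tBuOH/H2O) should give the arylacetic acid F1. Activation with tBuCOCl and iPr2NEt gives the mixed pivalic anhydride F2 in the flask. An isothiourea catalyst (benzotetramisole, in the enantiomer that delivers 3R, both being available) turns F2 into its ammonium enolate, which undergoes Michael addition–lactonisation with quinone methide 18 released from 17 by iPr2NEt. This forms the same two bonds in one operation and gives the (3R)-3-aryl-3,4-dihydrocoumarin F3. Reduction with iBu2AlH at −78 °C returns to the route at lactol 19.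

Step 4. C–C bond formation may be slow at the quinone methide carbon that carries the doubly ortho-substituted aryl group, so that 10 is diverted into amine adducts or dimers and the trans selectivity falls. The fallback sets out from 6 and from enol ether 8, taken from step 3 by omitting the acid treatment. A chiral BINOL-derived phosphoric acid of the 3,3′-bis(2,4,6-triisopropylphenyl) type (enantiomer chosen for 3R,4S) catalyses dehydration of 6 and an inverse-electron-demand hetero-Diels–Alder reaction of 10 with the small, catalyst-free enol ether. This should give the 2-methoxychroman F4, which loses its methoxy group under the conditions of step 5 and returns to the route at 12.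

Step 2. The ortho-bromoaryllithium may lose LiBr (aryne formation) before it has added to the phenolate-deactivated aldehyde. The fallback sets out from 3 and aryllithium 4. Boc2O, iPr2NEt and DMAP convert 3 into the O-tert-butoxycarbonyl aldehyde F5, which is no longer deactivated, so 4 should add at −78 °C. The new alkoxide takes over the Boc group from the phenol oxygen, and a cold acidic quench gives the benzylic tert-butyl carbonate F6. Under the amine catalyst of step 4, with NaHCO3 in place of PhCO2H, F6 eliminates tert-butyl carbonate to give quinone methide 10, and the route is rejoined at 11.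

**Further compounds**

F1 | step 8 | 2-{2-[(3R,4S)-7-(benzyloxy)-3-[2-(benzyloxy)-4,5-dimethoxyphenyl]chroman-4-yl]-3-methoxy-5-(triisopropylsilyloxy)phenyl}acetic acid | COc1cc(OCc2ccccc2)c([C@@H]2COc3cc(OCc4ccccc4)ccc3[C@H]2c2c(OC)cc(O[Si](C(C)C)(C(C)C)C(C)C)cc2CC(=O)O)cc1OC
F2 | step 8 | mixed anhydride of F1 with pivalic acid | COc1cc(OCc2ccccc2)c([C@@H]2COc3cc(OCc4ccccc4)ccc3[C@H]2c2c(OC)cc(O[Si](C(C)C)(C(C)C)C(C)C)cc2CC(=O)OC(=O)C(C)(C)C)cc1OC
F3 | step 8 | (3R)-7-(benzyloxy)-3-{2-[(3R,4S)-7-(benzyloxy)-3-[2-(benzyloxy)-4,5-dimethoxyphenyl]chroman-4-yl]-3-methoxy-5-(triisopropylsilyloxy)phenyl}chroman-2-one | COc1cc(OCc2ccccc2)c([C@@H]2COc3cc(OCc4ccccc4)ccc3[C@H]2c2c(OC)cc(O[Si](C(C)C)(C(C)C)C(C)C)cc2[C@@H]2C(=O)Oc3cc(OCc4ccccc4)ccc3C2)cc1OC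
F4 | step 4 | (3R,4S)-7-(benzyloxy)-3-[2-(benzyloxy)-4,5-dimethoxyphenyl]-4-[2-bromo-6-methoxy-4-(triisopropylsilyloxy)phenyl]-2-methoxychromane (C2 anomers) | COc1cc(OCc2ccccc2)c([C@@H]2C(OC)Oc3cc(OCc4ccccc4)ccc3[C@H]2c2c(OC)cc(O[Si](C(C)C)(C(C)C)C(C)C)cc2Br)cc1OC
F5 | step 2 | 5-(benzyloxy)-2-formylphenyl tert-butyl carbonate | O=Cc1ccc(OCc2ccccc2)cc1OC(=O)OC(C)(C)C
F6 | step 2 | rac-[4-(benzyloxy)-2-hydroxyphenyl][2-bromo-6-methoxy-4-(triisopropylsilyloxy)phenyl]methyl tert-butyl carbonate | CC(C)(C)OC(=O)OC(c1ccc(OCc2ccccc2)cc1O)c1c(OC)cc(O[Si](C(C)C)(C(C)C)C(C)C)cc1Br
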